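## Retrosynthetic overview
1. C24–O bond and the (E)-C6=C7 olefin are made last, by a [2,3]-sigmatropic (Mislow–Evans) shift of a C6 allylic phenyl sulfoxide. The sulfide is carried through the route as the latent allylic alcohol.
2. The butenolide is the only ring and is closed one step earlier, by acylation and intramolecular Wittig reaction of a hydroxymethyl ketone with Ph3P=C=C=O. C25 comes from formaldehyde through a thiazolium cross-acyloin reaction on the C3 aldehyde.
3. C5–C6 is formed when an α-lithiated C19 allyl phenyl sulfide opens a three-carbon epoxy alcohol. That epoxy alcohol supplies C3–C5 and the only stereocentre (C4), whose C–O bond is never broken.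
4. C8–C9 is formed from the dianion of a C4 allylic alcohol and a C15 (E,E)-allylic bromide.

Assumption and numbering: (2E,6E)-farnesyl bromide and (S)-glycidol are bought as single isomers. Atom numbers are lactone C1(=O), C2, C3, C25 (OCH2), carbinol C4, C5, C6=C7, C24 (CH2OH), C8 onwards along the chain. The transient centres at C6 and at sulfur are carried as mixtures because the rearrangement erases them.

## Route

Step 1
Reactants: 1 2-methylprop-2-en-1-ol (methallyl alcohol); 2 (2E,6E)-farnesyl bromide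
Product: 4 (5E,9E)-6,10,14-trimethyl-2-methylidenepentadeca-5,9,13-trien-1-ol, via dilithiated methallyl alcohol 3 (not isolated)
Conditions: 1, n-BuLi (2.2 equiv), TMEDA, Et2O, 0 °C → rt; then 2, THF, −78 °C → rt; H2O
Reagents that add atoms: none
Why: Double deprotonation gives the symmetrical oxido-allyl dianion, whose carbon terminus displaces the primary allylic bromide by SN2 (dianion alkylation), forming C8–C9 without touching the E olefins or creating a stereocentre.

Step 2
Reactants: 4 (5E,9E)-6,10,14-trimethyl-2-methylidenepentadeca-5,9,13-trien-1-ol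
Product: 5 {[(5E,9E)-6,10,14-trimethyl-2-methylidenepentadeca-5,9,13-trien-1-yl]sulfanyl}benzene
Conditions: PhSSPh, PBu3, THF, rt
Reagents that add atoms: diphenyl disulfide, c1ccc(cc1)SSc1ccccc1
Why: In this Hata-type redox condensation the alkoxyphosphonium ion is displaced by thiolate, and SN2 and SN2' attack give the same sulfide because both allyl termini are CH2.

Step 3
Reactants: 5 {[(5E,9E)-6,10,14-trimethyl-2-methylidenepentadeca-5,9,13-trien-1-yl]sulfanyl}benzene; 6 (S)-glycidol
Product: 10 (2R,8E,12E)-9,13,17-trimethyl-5-methylidene-4-(phenylsulfanyl)-1,2-bis(triethylsilyloxy)octadeca-8,12,16-triene (both C4-chain epimers), via alpha-lithio sulfide 7 (not isolated), via lithium (S)-glycidoxide 8 (not isolated), via dilithium dialkoxide 9 (not isolated)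
Conditions: 5, n-BuLi, THF, −78 → −20 °C; 6, n-BuLi, THF, −78 °C; combine, DMPU, −78 °C → rt; then Et3SiCl, 0 °C
Reagents that add atoms: chlorotriethylsilane, CC[Si](Cl)(CC)CC
Why: The thioallyl anion attacks through its α-carbon at the unsubstituted epoxide carbon (SN2 epoxide opening, Biellmann-type alkylation), so the bought C–O bond stays intact and C4 is (R); the Payne shift of 8 is degenerate and does not scramble it, and both alkoxides are capped in the same flask.

Step 4
Reactants: 10 (2R,8E,12E)-9,13,17-trimethyl-5-methylidene-4-(phenylsulfanyl)-1,2-bis(triethylsilyloxy)octadeca-8,12,16-triene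
Product: 12 (2R,8E,12E)-9,13,17-trimethyl-5-methylidene-4-(phenylsulfanyl)-2-(triethylsilyloxy)octadeca-8,12,16-trienal, via alkoxysulfonium chloride 11 (not isolated)
Conditions: (COCl)2, DMSO, CH2Cl2, −78 → −40 °C; then Et3N, −78 → 0 °C
Reagents that add atoms: none
Why: In the selective Swern oxidation of silyl ethers only the unhindered primary triethylsilyl ether is exchanged for the alkoxysulfonium ion and collapses to the aldehyde, while the secondary ether, the aryl sulfide, the olefins and C4 are left alone.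

Step 5
Reactants: 12 (2R,8E,12E)-9,13,17-trimethyl-5-methylidene-4-(phenylsulfanyl)-2-(triethylsilyloxy)octadeca-8,12,16-trienal
Product: 13 (3R,9E,13E)-1-hydroxy-10,14,18-trimethyl-6-methylidene-5-(phenylsulfanyl)-3-(triethylsilyloxy)nonadeca-9,13,17-trien-2-one
Conditions: paraformaldehyde, 3-benzyl-5-(2-hydroxyethyl)-4-methylthiazolium chloride (10 mol %), i-Pr2NEt (20 mol %), THF, 60 °C
Reagents that add atoms: formaldehyde (as paraformaldehyde), C=O
Why: The achiral thiazolylidene turns the hindered aldehyde into its acyl-anion (Breslow) equivalent, which adds to the much more electrophilic formaldehyde (cross-acyloin hydroxymethylation), installing C25 without involving the C4–H bond.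

Step 6
Reactants: 13 (3R,9E,13E)-1-hydroxy-10,14,18-trimethyl-6-methylidene-5-(phenylsulfanyl)-3-(triethylsilyloxy)nonadeca-9,13,17-trien-2-one
Product: 15 4-[(1R,7E,11E)-8,12,16-trimethyl-4-methylidene-3-(phenylsulfanyl)-1-(triethylsilyloxy)heptadeca-7,11,15-trien-1-yl]furan-2(5H)-one, via ester phosphorane 14 (not isolated)
Conditions: Ph3P=C=C=O, toluene, 80 °C
Reagents that add atoms: (triphenylphosphoranylidene)ketene (Bestmann ylide), O=C=C=P(c1ccccc1)(c1ccccc1)c1ccccc1
Why: The only free hydroxyl adds to the cumulated ylide and the resulting stabilised phosphorane closes on the adjacent ketone (Bestmann acylation then intramolecular Wittig), giving the 4-substituted butenolide under neutral conditions that do not enolise C4.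

Step 7
Reactants: 15 4-[(1R,7E,11E)-8,12,16-trimethyl-4-methylidene-3-(phenylsulfanyl)-1-(triethylsilyloxy)heptadeca-7,11,15-trien-1-yl]furan-2(5H)-one
Product: 19 hippolide C, via allylic sulfoxide 16 (not isolated), via allylic sulfenate 17 (not isolated), via triethylsilyl ether 18 (not isolated)
Conditions: mCPBA (1.0 equiv), CH2Cl2, −78 °C; then P(OMe)3, MeOH, −78 °C → rt; then PPTS (cat.), rt
Reagents that add atoms: 3-chloroperoxybenzoic acid (mCPBA), O=C(OO)c1cccc(Cl)c1
Why: Sulfur is oxidised far faster than the olefins, and the allylic sulfoxide then undergoes the [2,3]-sigmatropic Mislow–Evans shift through an envelope with the C5 chain pseudo-equatorial, forming the C24–O bond and the (E)-C6=C7 olefin (CH2OH trans to C5); the phosphite cleaves the S–O bond, mild acid methanolysis removes the silyl ether, and C4 stays (R) as a spectator.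

## Compound list
1 | 2-methylprop-2-en-1-ol | CC(=C)CO | starting material
2 | (2E,6E)-farnesyl bromide | CC(C)=CCC/C(C)=C/CC/C(C)=C/CBr | starting material
3 | dilithiated methallyl alcohol | [Li]CC(=C)CO[Li] | intermediate
4 | (5E,9E)-6,10,14-trimethyl-2-methylidenepentadeca-5,9,13-trien-1-ol | CC(C)=CCC/C(C)=C/CC/C(C)=C/CCC(=C)CO | intermediate
5 | C19 allyl phenyl sulfide | CC(C)=CCC/C(C)=C/CC/C(C)=C/CCC(=C)CSc1ccccc1 | intermediate
6 | (S)-glycidol | OC[C@H]1CO1 | starting material
7 | alpha-lithio sulfide | CC(C)=CCC/C(C)=C/CC/C(C)=C/CCC(=C)C([Li])Sc1ccccc1 | intermediate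
8 | lithium (S)-glycidoxide | [Li]OC[C@H]1CO1 | intermediate
9 | dilithium dialkoxide of the (2R)-1,2-diol | CC(C)=CCC/C(C)=C/CC/C(C)=C/CCC(=C)C(Sc1ccccc1)C[C@@H](O[Li])CO[Li] | intermediate
10 | (2R)-bis(triethylsilyl) ether sulfide | CC(C)=CCC/C(C)=C/CC/C(C)=C/CCC(=C)C(Sc1ccccc1)C[C@@H](O[Si](CC)(CC)CC)CO[Si](CC)(CC)CC | intermediate
11 | alkoxysulfonium chloride | CC(C)=CCC/C(C)=C/CC/C(C)=C/CCC(=C)C(Sc1ccccc1)C[C@@H](O[Si](CC)(CC)CC)CO[S+](C)C.[Cl-] | intermediate
12 | (2R)-2-(triethylsilyloxy) aldehyde | CC(C)=CCC/C(C)=C/CC/C(C)=C/CCC(=C)C(Sc1ccccc1)C[C@@H](O[Si](CC)(CC)CC)C=O | intermediate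
13 | (3R)-1-hydroxy-3-(triethylsilyloxy)-2-ketone | CC(C)=CCC/C(C)=C/CC/C(C)=C/CCC(=C)C(Sc1ccccc1)C[C@@H](O[Si](CC)(CC)CC)C(=O)CO | intermediate
14 | ester phosphorane | CC(C)=CCC/C(C)=C/CC/C(C)=C/CCC(=C)C(Sc1ccccc1)C[C@@H](O[Si](CC)(CC)CC)C(=O)COC(=O)C=P(c1ccccc1)(c1ccccc1)c1ccccc1 | intermediate
15 | (1R)-butenolide allylic sulfide | CC(C)=CCC/C(C)=C/CC/C(C)=C/CCC(=C)C(C[C@@H](O[Si](CC)(CC)CC)C1=CC(=O)OC1)Sc1ccccc1 | intermediate
16 | allylic sulfoxide | CC(C)=CCC/C(C)=C/CC/C(C)=C/CCC(=C)C(C[C@@H](O[Si](CC)(CC)CC)C1=CC(=O)OC1)S(=O)c1ccccc1 | intermediate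
17 | (E)-allylic benzenesulfenate | CC(C)=CCC/C(C)=C/CC/C(C)=C/CC/C(=C\C[C@@H](O[Si](CC)(CC)CC)C1=CC(=O)OC1)COSc1ccccc1 | intermediate
18 | 4-O-triethylsilyl hippolide C | CC(C)=CCC/C(C)=C/CC/C(C)=C/CC/C(=C\C[C@@H](O[Si](CC)(CC)CC)C1=CC(=O)OC1)CO | intermediate
19 | hippolide C, 4-[(1R,3E,7E,11E)-1-hydroxy-4-(hydroxymethyl)-8,12,16-trimethylheptadeca-3,7,11,15-tetraen-1-yl]furan-2(5H)-one | CC(C)=CCC/C(C)=C/CC/C(C)=C/CC/C(=C\C[C@@H](O)C1=CC(=O)OC1)CO | target

## Summary
Total step count: 7. Longest linear sequence: 7 (steps 1–7 from 1 and 2; 6 enters at step 3).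

Steps most likely to fail:

**Step 3** (α versus γ attack of the thioallyl anion, and low reactivity of the anionic epoxide). The fallback sets out from 6 and 7 and comes back at 10. It replaces ring opening by an SN2 alkylation with a preformed, fully protected halide. Compound 6 is silylated (Et3SiCl, imidazole, CH2Cl2) to triethylsilyl glycidyl ether F1. The epoxide is then opened at its CH2 terminus with Et3SiI made from Et3SiCl and NaI in MeCN, which gives bis(triethylsilyl) iodide F2. Anion 7 is alkylated with F2 in THF–DMPU (−78 → −20 °C), where α-alkylation of thioallyl anions by primary halides is the rule, and this gives 10 directly.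

**Step 4** (the activated DMSO may attack the allyl sulfide or the secondary silyl ether). The fallback sets out from 10 and comes back at 12. Deprotection and oxidation are separated. PPTS in MeOH–CH2Cl2 at −10 °C removes only the primary silyl group to give primary alcohol F3. This is then oxidised with SO3·pyridine, DMSO and Et3N (Parikh–Doering) to 12.

**Step 5** (cross-acyloin reaction on an α-silyloxy aldehyde: low conversion, C4 epimerisation or silyl migration). The fallback sets out from 12 and comes back at 15, bypassing 13 and 14, and builds the ring by carbenoid homologation and a Horner–Wadsworth–Emmons closure.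
- LiCH2Cl (ICH2Cl, MeLi·LiBr, THF, −78 °C, AcOH quench at −78 °C) gives chlorohydrin F4.
- Dess–Martin periodinane with NaHCO3 gives chloromethyl ketone F5.
- Potassium diethylphosphonoacetate in DMF displaces chloride to give phosphonoacetate ester F6.
- LiCl and DBU in MeCN close F6 to 15.

## Further compounds
F1 | step 3 | triethylsilyl glycidyl ether, (R)-triethyl(oxiran-2-ylmethoxy)silane (same spatial arrangement as 6) | CC[Si](CC)(CC)OC[C@H]1CO1
F2 | step 3 | bis(triethylsilyl) iodide, (S)-1-iodo-2,3-bis(triethylsilyloxy)propane | IC[C@@H](O[Si](CC)(CC)CC)CO[Si](CC)(CC)CC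
F3 | step 4 | primary alcohol, (2R,8E,12E)-9,13,17-trimethyl-5-methylidene-4-(phenylsulfanyl)-2-(triethylsilyloxy)octadeca-8,12,16-trien-1-ol | CC(C)=CCC/C(C)=C/CC/C(C)=C/CCC(=C)C(Sc1ccccc1)C[C@@H](O[Si](CC)(CC)CC)CO
F4 | step 5 | chlorohydrin, (3R,9E,13E)-1-chloro-10,14,18-trimethyl-6-methylidene-5-(phenylsulfanyl)-3-(triethylsilyloxy)nonadeca-9,13,17-trien-2-ol | CC(C)=CCC/C(C)=C/CC/C(C)=C/CCC(=C)C(Sc1ccccc1)C[C@@H](O[Si](CC)(CC)CC)C(O)CCl
F5 | step 5 | chloromethyl ketone, (3R,9E,13E)-1-chloro-10,14,18-trimethyl-6-methylidene-5-(phenylsulfanyl)-3-(triethylsilyloxy)nonadeca-9,13,17-trien-2-one | CC(C)=CCC/C(C)=C/CC/C(C)=C/CCC(=C)C(Sc1ccccc1)C[C@@H](O[Si](CC)(CC)CC)C(=O)CCl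
F6 | step 5 | phosphonoacetate ester of 13 | CC(C)=CCC/C(C)=C/CC/C(C)=C/CCC(=C)C(Sc1ccccc1)C[C@@H](O[Si](CC)(CC)CC)C(=O)COC(=O)CP(=O)(OCC)OCC
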